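**Retrosynthetic overview**

1. Target 16 ⇐ ketone 15 (C9–OH-directed reduction of C7=O) ⇐ triol ketone 14 (angelates on the secondary C1 and C5 hydroxyls; the C7 ketone stands in for the C7 hydroxyl, the tertiary C9–OH needs no protection).
2. Key disconnection, both bonds in one operation: C1–C10 and C5–C6. 14 ⇐ hydroxy enone 6 (ring C6–C7–C8–C9–C10) + cyclopentenyl N-alkoxyphthalimide 12 (C1–C5 as a five-membered ring in which C1 and C5 are bonded). Reductive N–O cleavage, β-scission of the C1–C5 bond, Giese addition of the C1 radical to C10 and aldol addition of the C6 enolate to the C5 aldehyde insert the C10=C6 alkene into a ring bond of 12 (five- to seven-membered ring expansion).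
3. Enabling feature: in the seven-membered ring both carbons that flank the ring-fusion bond C10–C6 carry oxygen (O–C1–C10–C6–C5–O), so C1 and C5 can start as the vicinal dioxygenated carbons of a cyclopentene, while C10/C6 are the β/α carbons of the C7 ketone. The quaternary C6 keeps the aldol from eliminating, and both stereocentres of 12 become sp2, so all its stereoisomers converge.
4. Ring order: five-membered ring first (6, from silyloxycyclopentenone 1; its C9 carbinol is the only stereocentre carried in and steers C10, C1, C6, C5 and finally C7); seven-membered ring last, in the key step.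
5. 12 comes from 3-methylcyclopent-2-enone 7 (α′-hydroxylation, reduction, Mitsunobu reaction with N-hydroxyphthalimide).

Key step: step 11

Remark (locants used in the text, not IUPAC): seven-membered ring C1 (acyloxy CH next to the ring-fusion CH), C2 (CH2), C3 (methyl-bearing alkene carbon), C4 (alkene CH), C5 (second acyloxy CH), C6 (quaternary ring-fusion carbon with CH3), C10 (ring-fusion CH); five-membered ring C6, C7 (CHOH), C8 (CH2), C9 (C(OH)(i-Pr)), C10. α is the face of the C6 methyl and of C10–H, β the other face.

Assumption: compounds 1 and 7 are taken as commercially available.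

**Step 1**
Reactants: 1 (S)-4-(tert-butyldimethylsilyloxy)cyclopent-2-en-1-one
Product: 2 (1S,4S)-4-(tert-butyldimethylsilyloxy)-1-isopropylcyclopent-2-en-1-ol
Conditions: CeCl3 (anhydrous), i-PrMgCl, THF, −78 °C
Reagents that add atoms: isopropylmagnesium chloride, CC(C)[Mg]Cl
Why: Organocerium 1,2-addition (Imamoto conditions) suppresses enolisation, β-elimination of the silyloxy group and conjugate addition, and the nucleophile should enter anti to the C4 silyloxy group, which sets the tertiary carbinol as (S).

**Step 2**
Reactants: 2 (1S,4S)-4-(tert-butyldimethylsilyloxy)-1-isopropylcyclopent-2-en-1-ol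
Product: 3 (1S,4S)-1-isopropylcyclopent-2-ene-1,4-diol
Conditions: n-Bu4NF, THF, 0 °C
Reagents that add atoms: none
Why: Fluoride-mediated silyl ether cleavage; no stereocentre is touched and no ketone is yet present that could suffer retro-aldol opening.

**Step 3**
Reactants: 3 (1S,4S)-1-isopropylcyclopent-2-ene-1,4-diol
Product: 4 (S)-4-hydroxy-4-isopropylcyclopent-2-en-1-one
Conditions: MnO2, CH2Cl2, rt
Reagents that add atoms: none
Why: Allylic oxidation with MnO2 touches only the secondary allylic alcohol (the tertiary carbinol cannot be oxidised), and the controlling secondary stereocentre is erased after it has done its work.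

**Step 4**
Reactants: 4 (S)-4-hydroxy-4-isopropylcyclopent-2-en-1-one
Product: 5 (S)-4-hydroxy-2-iodo-4-isopropylcyclopent-2-en-1-one
Conditions: I2, pyridine, CH2Cl2, 0 °C to rt
Reagents that add atoms: iodine, [I][I]
Why: α-Iodination of an enone by the pyridine-mediated addition–iodination–elimination sequence (Johnson iodination) occurs only at the α-carbon and is mild enough for the γ-hydroxy enone.

**Step 5**
Reactants: 5 (S)-4-hydroxy-2-iodo-4-isopropylcyclopent-2-en-1-one
Product: 6 (S)-4-hydroxy-4-isopropyl-2-methylcyclopent-2-en-1-one
Conditions: SnMe4, Pd2(dba)3, AsPh3, CuI, NMP, 50 °C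
Reagents that add atoms: tetramethylstannane, C[Sn](C)(C)C
Why: Stille cross-coupling of the α-iodoenone under neutral conditions, so that the base-sensitive β-hydroxy ketone neither opens by retro-aldol reaction nor racemises.

**Step 6**
Reactants: 7 3-methylcyclopent-2-en-1-one
Product: 8 5-hydroxy-3-methylcyclopent-2-en-1-one (racemic)
Conditions: LiN(i-Pr)2, THF, −78 °C; 3-phenyl-2-(phenylsulfonyl)oxaziridine, −78 °C; AcOH
Reagents that add atoms: 3-phenyl-2-(phenylsulfonyl)oxaziridine, O=S(=O)(c1ccccc1)N1OC1c1ccccc1
Why: Kinetic deprotonation at the α′-CH2 and electrophilic hydroxylation of the cross-conjugated enolate (Davis oxidation); the new stereocentre may be racemic because it later becomes an sp2 radical centre.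

**Step 7**
Reactants: 8 5-hydroxy-3-methylcyclopent-2-en-1-one
Product: 9 3-methyl-5-(triethylsilyloxy)cyclopent-2-en-1-one (racemic)
Conditions: Et3SiCl, imidazole, CH2Cl2, 0 °C
Reagents that add atoms: chlorotriethylsilane, CC[Si](Cl)(CC)CC
Why: Standard silylation of the secondary alcohol; it tells the two oxygens apart before the ketone is reduced.

**Step 8**
Reactants: 9 3-methyl-5-(triethylsilyloxy)cyclopent-2-en-1-one
Product: 10 3-methyl-5-(triethylsilyloxy)cyclopent-2-en-1-ol (racemic; cis/trans mixture)
Conditions: i-Bu2AlH, CH2Cl2, −78 °C; aqueous KNaC4H4O6 work-up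
Reagents that add atoms: none
Why: 1,2-Reduction of the enone carbonyl with i-Bu2AlH gives the allylic alcohol; the cis/trans ratio does not matter because this carbon becomes the aldehyde carbon in the key step.

**Step 9**
Reactants: 10 3-methyl-5-(triethylsilyloxy)cyclopent-2-en-1-ol
Product: 11 2-{[3-methyl-5-(triethylsilyloxy)cyclopent-2-en-1-yl]oxy}isoindoline-1,3-dione (racemic; cis/trans mixture)
Conditions: N-hydroxyphthalimide, PPh3, DIAD, THF, 0 °C to rt
Reagents that add atoms: N-hydroxyphthalimide, O=C1N(O)C(=O)c2ccccc12
Why: Mitsunobu reaction with the acidic N-hydroxyphthalimide turns the allylic alcohol into the N-alkoxyphthalimide with inversion; the configuration is again irrelevant.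

**Step 10**
Reactants: 11 2-{[3-methyl-5-(triethylsilyloxy)cyclopent-2-en-1-yl]oxy}isoindoline-1,3-dione
Product: 12 2-[(5-hydroxy-3-methylcyclopent-2-en-1-yl)oxy]isoindoline-1,3-dione (racemic; cis/trans mixture)
Conditions: HF·pyridine, THF, 0 °C
Reagents that add atoms: none
Why: Buffered fluoride cleaves the triethylsilyl ether without touching the N–O bond or the imide; the free hydroxyl is wanted as a hydrogen-bond partner in the key step.

**Step 11**
Reactants: 6 (S)-4-hydroxy-4-isopropyl-2-methylcyclopent-2-en-1-one; 12 2-[(5-hydroxy-3-methylcyclopent-2-en-1-yl)oxy]isoindoline-1,3-dione (1.5 equiv)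
Product: 14 triol ketone (1α,5β,9β-trihydroxy-9α-isopropyl-3,6α-dimethylbicyclo[5.3.0]dec-3-en-7-one; cis-fused; 10α-H), via keto-enal enolate 13 (not isolated)
Conditions: Co(C5Me5)2 (2.2 equiv per 12, added over 2 h), THF, −60 °C; then AcOH, −60 °C
Reagents that add atoms: none
Why: Proposed new method: the outer-sphere donor Co(C5Me5)2 reduces the N–O bond of 12 to a cyclopentenyloxy radical, whose β-scission breaks the C1–C5 ring bond into the (Z)-enal (C5) and the α-hydroxyalkyl radical at C1; this radical adds to C10 of 6 (Giese addition), the C6 α-keto radical takes a second electron to give the metal-free enolate 13, and 13 adds to the aldehyde unveiled in the same event, so that the C10=C6 alkene is formally inserted into a σ-bond of the cyclopentenediol (two-carbon ring expansion). The closest known reaction types are the β-fragmentation of alkoxy radicals from singly reduced N-alkoxyphthalimides with Giese trapping, the photocatalytic ring-opening/Giese/aldol ring expansion of cycloalkanols with electron-poor alkenes, and radical–polar crossover cascades that end in an enolate aldol. The C1–C10 bond forms intermolecularly and the seven-membered ring then closes by a 7-(enolexo)-exo-trig aldol addition. C10 should be set by attack anti to the isopropyl group (syn to the small C9 hydroxyl), C1 by a staggered transition state with H over the ring, the radical hydroxyl hydrogen-bonded to C9–OH and the chain anti to C9, C6 by closure on the face that carries the new chain (cis fusion), and C5 by the C9 hydroxyl, which hydrogen-bonds the aldehyde oxygen on the β face while the free enolate oxygen repels it. The step needs chemoselective electron transfer (the donor, at about −1.5 V against SCE, reduces the N–O acceptor but neither enone nor enal, and its 18-electron cation neither binds the enolate nor oxidises the radical), regioselective scission (only the C1–C5 bond gives an O-stabilised radical and a conjugated aldehyde), a Z enal (fixed by the ring of 12) and radical capture faster than electron transfer (donor kept at low concentration by slow addition). Both stereocentres of 12 become sp2, so its four stereoisomers converge on one product.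

**Step 12**
Reactants: 14 triol ketone
Product: 15 1α,5β-bis[(Z)-2-methylbut-2-enoyloxy]-9β-hydroxy-9α-isopropyl-3,6α-dimethylbicyclo[5.3.0]dec-3-en-7-one
Conditions: angelic acid, 2,4,6-trichlorobenzoyl chloride, Et3N, toluene, rt; then 14, 75 °C (no DMAP)
Reagents that add atoms: angelic acid, C/C=C(/C)C(=O)O
Why: Yamaguchi-type mixed-anhydride acylation without DMAP transfers the (Z)-2-methylbut-2-enoyl group without Z to E isomerisation; only the two secondary hydroxyls react, the tertiary C9 hydroxyl is inert, and the acylated aldol can no longer undergo retro-aldol cleavage.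

**Step 13**
Reactants: 15 diangelate ketone
Product: 16 (1S,3R,3aR,4R,8R,8aR)-1,3-dihydroxy-1-isopropyl-3a,6-dimethyl-1,2,3,3a,4,7,8,8a-octahydroazulene-4,8-diyl bis[(Z)-2-methylbut-2-enoate] (CNP0249167.1)
Conditions: Me4NBH(OAc)3, MeCN/AcOH, −20 °C
Reagents that add atoms: none
Why: Hydroxyl-directed reduction of the β-hydroxy ketone (Evans–Saksena reduction): the C9 hydroxyl exchanges onto boron and delivers hydride to the β face of C7, which should give the 1,3-anti diol (C7–OH α, cis to the C6 methyl) and leave both enoates untouched.

**Compound list**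

1 | (S)-4-(tert-butyldimethylsilyloxy)cyclopent-2-en-1-one | O=C1C=C[C@@H](O[Si](C)(C)C(C)(C)C)C1 | starting material
2 | (1S,4S)-4-(tert-butyldimethylsilyloxy)-1-isopropylcyclopent-2-en-1-ol | CC(C)[C@]1(O)C=C[C@@H](O[Si](C)(C)C(C)(C)C)C1 | intermediate
3 | (1S,4S)-1-isopropylcyclopent-2-ene-1,4-diol | CC(C)[C@]1(O)C=C[C@@H](O)C1 | intermediate
4 | (S)-4-hydroxy-4-isopropylcyclopent-2-en-1-one | CC(C)[C@]1(O)C=CC(=O)C1 | intermediate
5 | (S)-4-hydroxy-2-iodo-4-isopropylcyclopent-2-en-1-one | CC(C)[C@]1(O)C=C(I)C(=O)C1 | intermediate
6 | (S)-4-hydroxy-4-isopropyl-2-methylcyclopent-2-en-1-one | CC(C)[C@]1(O)C=C(C)C(=O)C1 | intermediate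
7 | 3-methylcyclopent-2-en-1-one | CC1=CC(=O)CC1 | starting material
8 | 5-hydroxy-3-methylcyclopent-2-en-1-one (racemic) | CC1=CC(=O)C(O)C1 | intermediate
9 | 3-methyl-5-(triethylsilyloxy)cyclopent-2-en-1-one (racemic) | CC1=CC(=O)C(O[Si](CC)(CC)CC)C1 | intermediate
10 | 3-methyl-5-(triethylsilyloxy)cyclopent-2-en-1-ol (racemic, cis/trans mixture) | CC1=CC(O)C(O[Si](CC)(CC)CC)C1 | intermediate
11 | 2-{[3-methyl-5-(triethylsilyloxy)cyclopent-2-en-1-yl]oxy}isoindoline-1,3-dione (racemic, cis/trans mixture) | CC1=CC(ON2C(=O)c3ccccc3C2=O)C(O[Si](CC)(CC)CC)C1 | intermediate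
12 | 2-[(5-hydroxy-3-methylcyclopent-2-en-1-yl)oxy]isoindoline-1,3-dione (racemic, cis/trans mixture) | CC1=CC(ON2C(=O)c3ccccc3C2=O)C(O)C1 | intermediate
13 | keto-enal enolate: C6=C7 enolate of 4-hydroxy-3-[(Z)-1-hydroxy-3-methyl-5-oxopent-3-en-1-yl]-4-isopropyl-2-methylcyclopentanone, with C1, C9, C10 configured as in 14 (not isolated) | O=C/C=C(/C)C[C@@H](O)[C@H]1C(C)=C([O-])C[C@]1(O)C(C)C | intermediate
14 | triol ketone: 1α,5β,9β-trihydroxy-9α-isopropyl-3,6α-dimethylbicyclo[5.3.0]dec-3-en-7-one, cis-fused, 10α-H | O[C@@H]1CC(C)=C[C@@H](O)[C@@]2(C)C(=O)C[C@](O)(C(C)C)[C@@H]12 | intermediate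
15 | diangelate ketone: 1α,5β-bis[(Z)-2-methylbut-2-enoyloxy]-9β-hydroxy-9α-isopropyl-3,6α-dimethylbicyclo[5.3.0]dec-3-en-7-one | C/C=C(/C)C(=O)O[C@@H]1CC(C)=C[C@@H](OC(=O)/C(C)=C\C)[C@@]2(C)C(=O)C[C@](O)(C(C)C)[C@@H]12 | intermediate
16 | (1S,3R,3aR,4R,8R,8aR)-1,3-dihydroxy-1-isopropyl-3a,6-dimethyl-1,2,3,3a,4,7,8,8a-octahydroazulene-4,8-diyl bis[(Z)-2-methylbut-2-enoate] | C/C=C(/C)C(=O)O[C@@H]1CC(C)=C[C@@H](OC(=O)/C(C)=C\C)[C@@]2(C)[C@H](O)C[C@](O)(C(C)C)[C@@H]12 | target

**Step count and risk**

Total step count: 13. Longest linear sequence: 8 steps (steps 1–5, then 11–13; the branch through steps 6–10 is equally long).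

Steps most likely to fail:

1. Step 11 (proposed new method). The α-hydroxyalkyl radical may be lost to electron transfer before 6 captures it, the enolate may be protonated before it reaches the aldehyde, and facial selectivity at C1 or C5 may be poor. Fallback with known chemistry, stepwise: it sets out again from 6 and 12. The same alkoxy radical is generated under established photoredox conditions with a hydrogen-atom donor (fac-Ir(ppy)3, Hantzsch ester, MeCN, blue LEDs). β-Scission and Giese addition to 6 then end with hydrogen transfer to C6 and should give the keto lactol F1, in which the C1 hydroxyl has closed onto the (Z)-enal as a 2-hydroxy-5,6-dihydro-2H-pyran (C6 and the lactol carbon as mixtures). F1 is then closed by an equilibrating base-mediated intramolecular aldol addition (DBU, MeCN, 0 °C), in which only the C6 enolate can reach the aldehyde through a seven-membered transition state. The route is rejoined at 14.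

2. Step 12. The angeloyl group may isomerise Z to E during acyl activation, and acylation of the neopentyl-type C5 hydroxyl may stay incomplete. Fallback: it sets out from 14, which is esterified at both secondary hydroxyls with 2-[bis(2-methylphenoxy)phosphoryl]propanoic acid (DCC, DMAP, CH2Cl2) to the bis(phosphonopropionate) F2. A Z-selective Horner–Wadsworth–Emmons reaction of the Ando type with acetaldehyde (NaI, DBU, THF, −78 to 0 °C) then builds both (Z)-2-methylbut-2-enoates in place, and the route is rejoined at 15.

3. Step 9. Activation of the hindered allylic alcohol under Mitsunobu conditions may end in elimination to the diene or in allylic transposition. Fallback: it sets out from 10, which is converted into the methyl carbonate F3 (ClCO2Me, pyridine, CH2Cl2, 0 °C). Allylic substitution with N-hydroxyphthalimide under Pd(PPh3)4 catalysis (THF, rt; Tsuji–Trost O-allylation at the less substituted allyl terminus) then gives the N-alkoxyphthalimide, and the route is rejoined at 11.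

**Further compounds**

F1 | step 11 | keto lactol: 4-hydroxy-3-(6-hydroxy-4-methyl-3,6-dihydro-2H-pyran-2-yl)-4-isopropyl-2-methylcyclopentanone, with C1, C9, C10 configured as in 14 | CC1=CC(O)O[C@H](C1)[C@H]1C(C)C(=O)C[C@]1(O)C(C)C
F2 | step 12 | 1α,5β-bis{2-[bis(2-methylphenoxy)phosphoryl]propanoyloxy} derivative of 14 | CC(C(=O)O[C@@H]1CC(C)=C[C@@H](OC(=O)C(C)P(=O)(Oc3ccccc3C)Oc3ccccc3C)[C@@]2(C)C(=O)C[C@](O)(C(C)C)[C@@H]12)P(=O)(Oc1ccccc1C)Oc1ccccc1C
F3 | step 9 | methyl 3-methyl-5-(triethylsilyloxy)cyclopent-2-en-1-yl carbonate | COC(=O)OC1C=C(C)CC1O[Si](CC)(CC)CC
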